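**Retrosynthetic overview**

1. The target is an oplopane, that is a cadinane whose ring A (C-1 to C-6) has lost C-4 from the ring. The cyclopentane is therefore traced back to the cadinane hydroxy mesylate 20 by a semipinacol 1,2-shift of C-3 from C-4 to C-5, which copies the presumed cadinane-to-oplopane biogenesis and is the last step.
2. Enabling feature: in the chair of ring A of the trans-decalin, the tertiary carbinol C-4 (bearing CH3-15) lies next to C-5, which carries an equatorial sulfonate. The ring bond C3–C4 is antiperiplanar to C5–O, and C-4 becomes the acetyl carbon that the target carries on C-5, cis to O-3.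
3. 20 comes from triol 16, which comes from enone 13 by Luche reduction and hydroxyl-directed syn-dihydroxylation of C3=C4.
4. Ring B (with 8α-OH and the C10=C14 methylene) comes from a type 2 carbonyl-ene closure (C8–C9) of keto aldehyde 10. 10 comes from (R)-carvone, isobutyraldehyde and nitromethane (aldol condensation, Michael addition, Nef reaction).
5. Ring order: ring A is supplied six-membered by carvone, ring B is closed second, ring A is contracted to the five-membered ring last.

Key step: step 11

Remarks on the chemistry:
- Monocyclic compounds are numbered as carvone (C-1 carbonyl, C-2 methyl, C-5 isopropenyl, C-6 the α′ carbon).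
- Bicyclic compounds are numbered as cadinanes (ring A = C-1 to C-6 with CH3-15 on C-4; ring B = C-1, C-6 to C-10 with isopropyl on C-7 and C-14 on C-10). The target keeps this numbering as an oplopane (acetyl = C-4/C-15 on C-5). β is the face of H-1, α the face of H-6.
- Assumption: the hindered hydroxy mesylate 20 can be handled cold and is used without storage.

**Step 1**
Reactants: 1 (R)-(−)-carvone; 2 isobutyraldehyde
Product: 3 (5R,6R)-6-[(1R)-1-hydroxy-2-methylpropyl]-2-methyl-5-(prop-1-en-2-yl)cyclohex-2-en-1-one
Conditions: LiN(i-Pr)2, THF, −78 °C; then 2, −78 °C; AcOH quench at −78 °C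
Reagents that add atoms: none
Why: Kinetic α′-deprotonation of carvone and aldol addition should place the new bond at C-6 on the face opposite to the C-5 isopropenyl group (5,6-trans), and the closed chair transition state of the cyclic enolate should give mainly the anti carbinol, whose configuration is lost in step 2.

**Step 2**
Reactants: 3 aldol adduct
Product: 5 (5S,6E)-2-methyl-6-(2-methylpropylidene)-5-(prop-1-en-2-yl)cyclohex-2-en-1-one, via mesylate 4 (not isolated)
Conditions: MsCl, Et3N, CH2Cl2, 0 °C; then DBU, 0 °C to rt
Reagents that add atoms: methanesulfonyl chloride, CS(=O)(=O)Cl (its atoms stay only in intermediate 4)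
Why: Mesylation followed by E1cB elimination should give the more stable (E)-alkylidene ketone with the isopropyl group anti to the carbonyl; no stereocentre is formed and C-5 is spatially unchanged (the descriptor changes only by priority).

**Step 3**
Reactants: 5 cross-conjugated dienone; 6 nitromethane
Product: 7 (5R,6R)-2-methyl-6-[(2S)-3-methyl-1-nitrobutan-2-yl]-5-(prop-1-en-2-yl)cyclohex-2-en-1-one
Conditions: MeNO2 (10 equiv), DBU (0.2 equiv), MeCN, 0 °C
Reagents that add atoms: none
Why: Base-catalysed Michael addition of nitromethane should occur at the more electrophilic exocyclic s-cis enone; A(1,3) strain between the (E)-isobutylidene group and C-5 forces the isopropenyl group axial, so the nitronate adds to the opposite face of C-7 (7S), and C-6 is set trans by equilibrating protonation next to the ketone.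

**Step 4**
Reactants: 7 nitro ketone
Product: 10 (2S)-3-methyl-2-[(1R,6R)-3-methyl-2-oxo-6-(prop-1-en-2-yl)cyclohex-3-en-1-yl]butanal, via sodium nitronate 8 (not isolated), via aldimine 9 (not isolated)
Conditions: NaOMe, MeOH, −40 °C, short time; then transfer into aq. TiCl3, NH4OAc buffer (pH about 5 to 6), THF, 0 °C
Reagents that add atoms: water, O; sodium methoxide, C[O-].[Na+] (sodium only in intermediate 8)
Why: In this reductive Nef reaction the cold nitronate is reduced at once by trivalent titanium to the aldimine, which hydrolyses in the buffer; the short nitronate lifetime should suppress its addition to the ring enone, and the near-neutral medium should leave C-7 next to the new aldehyde untouched.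

**Step 5**
Reactants: 10 keto aldehyde
Product: 12 8α-hydroxycadina-3,10(14)-dien-5-one, via aluminium alkoxide 11 (not isolated)
Conditions: Me2AlCl (2.5 equiv), CH2Cl2, −78 to −30 °C; aq. Rochelle salt
Reagents that add atoms: dimethylaluminium chloride, C[Al](C)Cl (its atoms stay only in intermediate 11)
Why: The Lewis-acid-promoted type 2 intramolecular carbonyl-ene reaction should close ring B (C8–C9) through a chair transition state with the isopropyl group equatorial and the aldehyde oxygen axial (it must reach the allylic hydrogen of the isopropenyl methyl), which gives the axial 8α-alcohol cis to the isopropyl group and the exocyclic C10=C14 bond; the trans ring fusion follows from the 5,6-trans substituents.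

**Step 6**
Reactants: 12 hydroxy enone
Product: 13 8α-acetoxycadina-3,10(14)-dien-5-one
Conditions: Ac2O, pyridine, DMAP (cat.), CH2Cl2, rt
Reagents that add atoms: acetic anhydride, CC(=O)OC(C)=O
Why: DMAP-catalysed acylation of the only hydroxyl group should proceed without touching a stereocentre.

**Step 7**
Reactants: 13 acetoxy enone
Product: 14 8α-acetoxycadina-3,10(14)-dien-5α-ol
Conditions: NaBH4, CeCl3·7H2O, MeOH, −78 to −40 °C
Reagents that add atoms: none
Why: Luche 1,2-reduction with axial hydride attack should give the equatorial 5α-alcohol (as carvone gives cis-carveol); the equatorial approach is further blocked by the peri isopropyl group, and the acetate survives the cold, short reaction.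

**Step 8**
Reactants: 14 allylic alcohol
Product: 16 8α-acetoxycadin-10(14)-ene-3α,4α,5α-triol, via osmate ester 15 (not isolated)
Conditions: OsO4 (1.05 equiv), TMEDA (1.1 equiv), CH2Cl2, −78 °C; then aq. Na2SO3, THF, 60 °C
Reagents that add atoms: osmium tetroxide, O=[Os](=O)(=O)=O; TMEDA, CN(C)CCN(C)C (only in intermediate 15)
Why: In this hydrogen-bond-directed syn-dihydroxylation the OsO4·TMEDA complex should be delivered by the allylic 5α-OH to the α face of the trisubstituted C3=C4 bond, which sets 3α-OH and 4α-OH and should make this alkene react before the undirected exocyclic methylene.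

**Step 9**
Reactants: 16 triol; 17 angelic acid
Product: 19 8α-acetoxy-3α-angeloyloxycadin-10(14)-ene-4α,5α-diol, via mixed anhydride 18 (not isolated)
Conditions: 17, 2,4,6-trichlorobenzoyl chloride, Et3N, toluene, rt; then 16, 75 °C (no DMAP)
Reagents that add atoms: 2,4,6-trichlorobenzoyl chloride, O=C(Cl)c1c(Cl)cc(Cl)cc1Cl (its atoms stay only in intermediate 18)
Why: Yamaguchi-type mixed-anhydride esterification without DMAP should avoid angelate-to-tiglate isomerisation and should acylate the least hindered secondary 3α-OH, because 5α-OH is shielded by C-4 and the peri isopropyl group and 4-OH is tertiary.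

**Step 10**
Reactants: 19 diol
Product: 20 8α-acetoxy-3α-angeloyloxy-4α-hydroxycadin-10(14)-en-5α-yl methanesulfonate
Conditions: MsCl, Et3N, CH2Cl2, −20 to 0 °C; cold work-up, used directly
Reagents that add atoms: methanesulfonyl chloride, CS(=O)(=O)Cl
Why: Sulfene-type mesylation should convert the remaining secondary alcohol with retention at C-5, while the tertiary 4-OH stays free and cannot close an epoxide because it is cis to the leaving group.

**Step 11**
Reactants: 20 hydroxy mesylate
Product: 22 8α-acetoxy-3α-angeloyloxyoplop-10(14)-en-4-one, via diethylaluminium alkoxide 21 (not isolated)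
Conditions: Et3Al (3 equiv), CH2Cl2, −78 to −20 °C; aq. Rochelle salt, pH 7 buffer
Reagents that add atoms: triethylaluminium, CC[Al](CC)CC (its atoms stay only in intermediate 21)
Why: Et3Al deprotonates the tertiary 4α-OH (ethane is lost) and the aluminium alkoxide 21 pushes the antiperiplanar ring bond C3–C4 onto C-5 while the Lewis-acid-assisted equatorial 5α-mesylate leaves, so that C-4 becomes the acetyl carbonyl; this is a semipinacol rearrangement of a 2-hydroxy sulfonate, whose closest known type is the organoaluminium-promoted ring contraction of cyclohexane-1,2-diol monosulfonates to acylcyclopentanes. The cyclopentane (C-1, C-2, C-3, C-5, C-6) closes by a suprafacial 1,2-alkyl shift with backside displacement at C-5, not by an exo or endo cyclisation of a chain. The new stereocentre C-5 is formed with inversion, which places the acetyl group α and cis to the 3α-angelate; C-3 migrates with retention and C-1, C-6, C-7 and C-8 are untouched, so the trans ring fusion is carried over. The step needs migration of C-3 and not of C-1 (from C-6), methyl or hydride; the chair of ring A in the trans-decalin secures this, because only the two ring bonds are antiperiplanar to the equatorial C5–O bond and only C-4 carries the oxygen that stabilises the developing positive charge. Participation by the 3-ester is excluded because it is cis to the leaving group, the esters and the exocyclic alkene should not react with Et3Al at low temperature, and the peri strain between the 5α-mesylate and the 7α-isopropyl group is released in the transition state.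

**Compound list**

1 | (R)-(−)-carvone | CC1=CC[C@H](CC1=O)C(C)=C | starting material
2 | isobutyraldehyde (2-methylpropanal) | CC(C)C=O | starting material
3 | (5R,6R)-6-[(1R)-1-hydroxy-2-methylpropyl]-2-methyl-5-(prop-1-en-2-yl)cyclohex-2-en-1-one (5,6-trans; anti carbinol drawn, its configuration is lost in step 2) | C=C(C)[C@@H]1CC=C(C)C(=O)[C@H]1[C@H](O)C(C)C | intermediate
4 | methanesulfonate of 3 (not isolated) | C=C(C)[C@@H]1CC=C(C)C(=O)[C@H]1[C@H](OS(C)(=O)=O)C(C)C | intermediate
5 | (5S,6E)-2-methyl-6-(2-methylpropylidene)-5-(prop-1-en-2-yl)cyclohex-2-en-1-one (C-5 spatially as in 1) | C=C(C)[C@@H]1CC=C(C)C(=O)/C1=C/C(C)C | intermediate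
6 | nitromethane | C[N+](=O)[O-] | starting material
7 | (5R,6R)-2-methyl-6-[(2S)-3-methyl-1-nitrobutan-2-yl]-5-(prop-1-en-2-yl)cyclohex-2-en-1-one (5,6-trans) | C=C(C)[C@@H]1CC=C(C)C(=O)[C@H]1[C@@H](C[N+](=O)[O-])C(C)C | intermediate
8 | sodium nitronate of 7 (not isolated) | C=C(C)[C@@H]1CC=C(C)C(=O)[C@H]1[C@@H](C=[N+]([O-])[O-])C(C)C.[Na+] | intermediate
9 | aldimine from 8 (not isolated) | C=C(C)[C@@H]1CC=C(C)C(=O)[C@H]1[C@@H](C=N)C(C)C | intermediate
10 | (2S)-3-methyl-2-[(1R,6R)-3-methyl-2-oxo-6-(prop-1-en-2-yl)cyclohex-3-en-1-yl]butanal | C=C(C)[C@@H]1CC=C(C)C(=O)[C@H]1[C@@H](C=O)C(C)C | intermediate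
11 | O-chloro(methyl)aluminium alkoxide of 12 (not isolated) | C=C1C[C@@H](O[Al](C)Cl)[C@@H](C(C)C)[C@@H]2C(=O)C(C)=CC[C@@H]12 | intermediate
12 | 8α-hydroxycadina-3,10(14)-dien-5-one (trans-fused; 1β-H, 6α-H, 7α-isopropyl, axial 8α-OH) | C=C1C[C@@H](O)[C@@H](C(C)C)[C@@H]2C(=O)C(C)=CC[C@@H]12 | intermediate
13 | 8α-acetoxycadina-3,10(14)-dien-5-one | C=C1C[C@@H](OC(C)=O)[C@@H](C(C)C)[C@@H]2C(=O)C(C)=CC[C@@H]12 | intermediate
14 | 8α-acetoxycadina-3,10(14)-dien-5α-ol (equatorial 5-OH) | C=C1C[C@@H](OC(C)=O)[C@@H](C(C)C)[C@@H]2[C@@H](O)C(C)=CC[C@@H]12 | intermediate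
15 | cyclic 3α,4α-osmate ester of 14 (hexavalent osmium, TMEDA-ligated; not isolated) | C=C1C[C@@H](OC(C)=O)[C@@H](C(C)C)[C@@H]2[C@@H](O)[C@@]3(C)O[Os](=O)(=O)O[C@H]3C[C@@H]12.CN(C)CCN(C)C | intermediate
16 | 8α-acetoxycadin-10(14)-ene-3α,4α,5α-triol (4β-methyl) | C=C1C[C@@H](OC(C)=O)[C@@H](C(C)C)[C@@H]2[C@@H](O)[C@@](C)(O)[C@@H](O)C[C@@H]12 | intermediate
17 | angelic acid, (Z)-2-methylbut-2-enoic acid | C/C=C(/C)C(=O)O | starting material
18 | angelic 2,4,6-trichlorobenzoic anhydride (not isolated) | C/C=C(/C)C(=O)OC(=O)c1c(Cl)cc(Cl)cc1Cl | intermediate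
19 | 8α-acetoxy-3α-angeloyloxycadin-10(14)-ene-4α,5α-diol | C=C1C[C@@H](OC(C)=O)[C@@H](C(C)C)[C@@H]2[C@@H](O)[C@@](C)(O)[C@@H](OC(=O)/C(C)=C\C)C[C@@H]12 | intermediate
20 | 8α-acetoxy-3α-angeloyloxy-4α-hydroxycadin-10(14)-en-5α-yl methanesulfonate (equatorial mesylate) | C=C1C[C@@H](OC(C)=O)[C@@H](C(C)C)[C@@H]2[C@@H](OS(C)(=O)=O)[C@@](C)(O)[C@@H](OC(=O)/C(C)=C\C)C[C@@H]12 | intermediate
21 | 4-O-diethylaluminium alkoxide of 20 (not isolated) | C=C1C[C@@H](OC(C)=O)[C@@H](C(C)C)[C@@H]2[C@@H](OS(C)(=O)=O)[C@@](C)(O[Al](CC)CC)[C@@H](OC(=O)/C(C)=C\C)C[C@@H]12 | intermediate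
22 | 8α-acetoxy-3α-angeloyloxyoplop-10(14)-en-4-one (trans-hydrindane; 1β-H, 5β-H, 6α-H, 7α-isopropyl) | C=C1C[C@@H](OC(C)=O)[C@@H](C(C)C)[C@@H]2[C@@H](C(C)=O)[C@@H](OC(=O)/C(C)=C\C)C[C@@H]12 | target

**Step count and risks**

Total step count: 11. Longest linear sequence: 11 steps (from 1 to 22; the route is fully linear).

Steps most likely to fail:

1. Step 3 (Michael addition). Possible failures are competing conjugate addition at C-3 of the ring enone, a second, intramolecular Michael addition of the nitronate to that enone (closure of a bicyclo[2.2.2]octanone), and erosion of the C-7 selectivity if the addition becomes reversible. The fallback sets out from 5 and returns at 10, so it also bypasses the Nef step. 2-Lithio-1,3-dithiane (from 1,3-dithiane and n-BuLi) in THF/HMPA at −78 °C should add irreversibly to the exocyclic enone from the same face as a formyl anion equivalent whose adduct carries no acidic C–H. Quench with aq. NH4Cl and equilibration at C-6 with catalytic DBU should give the 5,6-trans dithiane adduct F1. Alkylative hydrolysis (MeI, CaCO3, aq. MeCN, 40 °C) then releases aldehyde 10.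

2. Step 8 (directed dihydroxylation). Possible failures are competitive osmylation of the exocyclic C10=C14 bond and incomplete hydrogen-bond delivery. The fallback sets out from 13 and returns at 16; it masks the exocyclic alkene while the ring enone C=C is still electron-poor. mCPBA (NaHCO3, CH2Cl2, 0 °C) should give the 10,14-spiro-epoxide F2 (β-oxygen drawn; either epimer serves). Luche reduction as in step 7 gives the epoxy allylic alcohol F3. OsO4·TMEDA as in step 8, now with a single alkene, gives the epoxy triol F4. Radical deoxygenation with Cp2TiCl (trivalent titanium, generated from Cp2TiCl2 and Zn in THF) restores the exocyclic methylene and gives 16.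

3. Step 11 (key step). Possible failures are slow migration of the acyloxy-bearing C-3, which would leave time for 1,2-acyl transfer from O-3 to the aluminium alkoxide at O-4, and β-elimination of angelic acid from the product. The fallback sets out from 16 and returns at 22; it makes the migrating carbon more electron-rich and moves the esterification to the end. TESCl and imidazole (DMF, 0 °C) should silylate the least hindered 3α-OH to give the 3-O-triethylsilyl triol F5. MsCl and Et3N give its 5α-mesylate F6. Et3Al (CH2Cl2, −78 °C) gives the ring-contracted 3α-silyloxy ketone F7. HF·pyridine (THF, 0 °C) gives the β-hydroxy ketone F8. Esterification with 17 by the mixed-anhydride method of step 9 (toluene, at most 60 °C) then gives 22.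

Further compounds

F1 | step 3 | (5R,6R)-6-[(1S)-1-(1,3-dithian-2-yl)-2-methylpropyl]-2-methyl-5-(prop-1-en-2-yl)cyclohex-2-en-1-one | C=C(C)[C@@H]1CC=C(C)C(=O)[C@H]1[C@@H](C1SCCCS1)C(C)C
F2 | step 8 | 8α-acetoxy-10,14-epoxycadin-3-en-5-one (spiro-epoxide, β-oxygen drawn) | C1O[C@@]12C[C@@H](OC(C)=O)[C@@H](C(C)C)[C@@H]3C(=O)C(C)=CC[C@@H]23
F3 | step 8 | 8α-acetoxy-10,14-epoxycadin-3-en-5α-ol | C1O[C@@]12C[C@@H](OC(C)=O)[C@@H](C(C)C)[C@@H]3[C@@H](O)C(C)=CC[C@@H]23
F4 | step 8 | 8α-acetoxy-10,14-epoxycadinane-3α,4α,5α-triol | C1O[C@@]12C[C@@H](OC(C)=O)[C@@H](C(C)C)[C@@H]3[C@@H](O)[C@@](C)(O)[C@@H](O)C[C@@H]23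
F5 | step 11 | 8α-acetoxy-3α-(triethylsilyloxy)cadin-10(14)-ene-4α,5α-diol | C=C1C[C@@H](OC(C)=O)[C@@H](C(C)C)[C@@H]2[C@@H](O)[C@@](C)(O)[C@@H](O[Si](CC)(CC)CC)C[C@@H]12
F6 | step 11 | 8α-acetoxy-4α-hydroxy-3α-(triethylsilyloxy)cadin-10(14)-en-5α-yl methanesulfonate | C=C1C[C@@H](OC(C)=O)[C@@H](C(C)C)[C@@H]2[C@@H](OS(C)(=O)=O)[C@@](C)(O)[C@@H](O[Si](CC)(CC)CC)C[C@@H]12
F7 | step 11 | 8α-acetoxy-3α-(triethylsilyloxy)oplop-10(14)-en-4-one | C=C1C[C@@H](OC(C)=O)[C@@H](C(C)C)[C@@H]2[C@@H](C(C)=O)[C@@H](O[Si](CC)(CC)CC)C[C@@H]12
F8 | step 11 | 8α-acetoxy-3α-hydroxyoplop-10(14)-en-4-one | C=C1C[C@@H](OC(C)=O)[C@@H](C(C)C)[C@@H]2[C@@H](C(C)=O)[C@@H](O)C[C@@H]12
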